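The data stem from a simulated flask on assumed constants, and the scatter is random.

The pitfall is to count back-mixing against a stirred tank by habit, even when the wanted product reacts on.

| flask | substrate | remark | time |
|---|---|---|---|
| Monday's | 0.20 M | run made earlier |  |
| Friday's | 0.10 M | run made earlier |  |
| beta | 0.20 M | one stirred flow tank at steady state, fed with the mixture as stated, mean residence time 20 h |  |
| zeta | 0.20 M | plug flow through a tube for 20 h, no back-mixing | 20 h |
| eta | 0.20 M | a closed flask charged with all of it at once and left for 20 h | 20 h |

| run | time / h | target / % | over-reaction product / % | substrate / % |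
|---|---|---|---|---|
| Monday's | 2.50 | 42 | 26 | 0 |
| Monday's | 5.00 | 23 | 43 | 1 |
| Monday's | 8.00 | 8 | 54 | 2 |
| Monday's | 10.0 | 7 | 55 | 0 |
| Monday's | 12.0 | 5 | 58 | 1 |
| Friday's | 0.333 | 52 | 2 | 24 |
| Friday's | 1.00 | 56 | 9 | 2 |
| Friday's | 2.00 | 48 | 25 | 1 |
| Friday's | 3.00 | 35 | 32 | 0 |
| Friday's | 4.00 | 36 | 39 | 1 |

(scatter of a reading: 1.5 percentage points)
- the set-up with the highest share of target in all that became target or over-reaction product, at the outlet or at the end ("none" if the first two lie within 2 percentage points) (beta / zeta / eta / none)
- share of target in all that became target or over-reaction product, at the outlet or at the end, beta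
- share of target in all that became target or over-reaction product, at the outlet or at the end, zeta
- share of target in all that became target or over-reaction product, at the outlet or at the end, eta
- the stated concentrations are those of everything mixed, before any reaction; amounts are the same in each set-up
- the earlier runs were made in a closed, stirred flask

We turn the question round: what would have to be true for tube zeta or closed flask eta to beat tank beta?

1. Monday's run has the same charge as all three set-ups. Substrate reads 0% at 2.50 h. Target then falls from 42% to 5% by 12.0 h, a drop of 37 percentage points, while over-reaction product gains 32 points. We take these two as near enough to count target's loss as that product's gain.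

2. Taking the loss as first order, dT/dt = −kT for target T integrates to T falling as e^(−kt). These readings give k = 0.224 h⁻¹, with their scatter.

3. Our quantity is n = kt, the target lifetimes spent in the time t, which in tank beta is the mean residence time (a Damköhler number). Here n = 4.48.

4. Taking target as formed at once, zeta and eta share the same n and give a share of e^(−n), or 1.13%. In beta at steady state, target formed either leaves by the outflow or reacts on, in the ratio 1 to n, so the share is 1/(1 + n), or 18.2%.

5. For the opposite outcome, e^n would have to lie below 1 + n, but for positive n it lies above. A tie would need a gap under 2 points, and ours is larger, at 17 points.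

The forecast, slightly above our figures, names beta, with 18.5%, 1.3% and 1.3% for beta, zeta and eta, because “its residence-time distribution lets some target escape early”.

The simulation gives beta, with 18.5%, 1.30% and 1.30%.

    substrate → intermediate A (k = 2.60 × 10⁻⁴ s⁻¹)
    2 substrate → homo dimer (k = 0.00110 L mol⁻¹ s⁻¹)
    target → over-reaction product (k = 6.10 × 10⁻⁵ s⁻¹)
    intermediate B ⇌ intermediate C (K = 1.40, k = 0.00150 s⁻¹)
    intermediate A ⇌ intermediate B (K = 18.0, k = 8.30 × 10⁻⁵ s⁻¹)
    substrate → target (k = 8.70 × 10⁻⁴ s⁻¹)

Target's half-life by its step to over-reaction product, 3.2 h, is shorter than the 20 h available. Back-mixing is the main reason for the share in tank beta: the share is 18.5% with it and 1.30% without it.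

Flask eta stopped at 12 h has n = 2.69, so e^(−n) gives 6.80%. The computed share is 7.55%.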